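The numbers in the tables stem from a simulated flask with made-up constants; noise was put on by code.

In the green run G creeps up to 8 % in 10.0 h beside a D that stays near 12 %, so G counts how long D has stood.

| flask | E | X | Q | remark | time |
|---|---|---|---|---|---|
| green | 0.40 M | 1 equiv | 5 equiv | run made earlier |  |
| teal | 0.40 M | 0.50 equiv | 5 equiv | run made earlier |  |
| amber | 0.40 M | 2 equiv | 5 equiv | run made earlier |  |
| red | 0.40 M | 1 equiv | 2.5 equiv | run made earlier |  |
| gamma | 0.40 M | 1.00 equiv (fed, over 6.0 h) | 5.00 equiv | all else is in the flask from the start; the feed brings no volume worth counting | 10 h |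
| beta | 0.40 M | 1.00 equiv | 5.00 equiv | everything together at the start | 10 h |
| delta | 0.40 M (fed, over 6.0 h) | 1.00 equiv | 5.00 equiv | all else is in the flask from the start; the feed brings no volume worth counting | 10 h |

- green (time / h: D / %, G / %): 2.50: 13, 2; 5.00: 14, 3; 8.00: 11, 8; 10.0: 12, 8
- teal (time / h: D / %, G / %): 3.00: 6, 0; 6.00: 5, 0; 10.0: 1, 1; 12.0: 0, 3
- amber (time / h: D / %, G / %): 3.00: 34, 5; 6.00: 37, 10; 10.0: 34, 23; 12.0: 34, 27
- red (time / h: D / %, G / %): 3.00: 14, 0; 6.00: 14, 3; 10.0: 12, 9; 12.0: 10, 11

(each reading ± 2 percentage points)

* the best flask by share of D in D plus G; "all alike" if 1.5 percentage points covers them all (gamma / beta / delta / all alike)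
* share of D in D plus G at the end, gamma
* share of D in D plus G at the end, beta
* share of D in D plus G at the end, delta



1. Green has a mean D of 12.5 % as a share of the charge. This gives 0.0640 /h, the leak rate g: G at the last reading divided by mean D and by time. It is a reading, and its time 15.6 h is longer than the flask's 10 h.

2. With r the mean of D over the run divided by D at the end, the share of D in D plus G (the selectivity) is 1/(1 + g·r·t).

3. The height of D in the flask asked about cancels from this share, but g rests on the green D. A green mean D higher by half of 2 percentage points, the scatter of a mean of 4 readings, moves the beta share by 1.8 points.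

4. The scatter on G is a quarter of the green reading. Such an error in g moves the beta share by 5.4 points, and it moves gamma, beta and delta the same way.

5. The shape r separates the flasks. D holds two exchanged ligands, so with X fed it is taken to rise as time squared, with a mean of a third of its final height during the feed. With E fed it rises linearly, with a mean of half. After the feed it is taken as flat.

6. So r is 0.600 for gamma, 0.700 for delta and 1 for beta. The shares reckoned here are 72.3 %, 69.1 % and 61.0 %.

7. The forecast names gamma, with 71 % for gamma, 60 % for beta and 67 % for delta, on the ground that “Feeding X holds D low early”. The reckoning here stands higher for gamma and for delta.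

    E + X → Q + L (k = 1.53 /M/h)
    L + X → Q + D (k = 0.887 /M/h)
    D ⇌ G (K = 1.90, k = 0.0842 /h)
    L → J (k = 0.214 /h)

The flasks give 73.1 % for gamma, 60.7 % for beta and 68.2 % for delta, so gamma leads. The same g serves the neighbour, gamma read at 15 h. At 10.0 h gamma holds G 4.27 % and D 11.6 %, and at 15.0 h it holds D 9.95 %. The mean D over the added 5.00 h then brings G to 7.71 %, a share of 56.3 %. The neighbour stands at G 7.51 % and a share of 57.0 %.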